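**Strategy.** The oxocene ring (O1, C2–C8; C2 carries ethyl, C3=C4 is the Z alkene, C5 and C6 carry the acetates, C8 the side chain) is not closed directly. It is grown from a seven-membered 1,3-dioxepane, the propanal acetal of the C8 and C5 hydroxyls. A Lewis acid opens the acetal to an oxocarbenium ion at O1=C2, and the (Z)-vinylsilane on C5 attacks it: C3=C4 is inserted between C2 and C5, the C5 oxygen leaves the ring as a hydroxyl, and the C2 stereocentre and the ring Z-olefin are set in one operation. The step exploits the allylic ether O1–C2–C3=C4 flanked by the oxygenated C5. The chloro enyne arm is added last.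

Key step: step 8

Remark: ring compounds are numbered as in the oxocene above. The acetal carbon of 11 and 12 is carried as an epimer mixture, because it becomes planar in step 8.

**Step 1**
Reactants: 1 (R)-5-(hydroxymethyl)dihydrofuran-2(3H)-one
Product: 2 (R)-5-{[(tert-butyldiphenylsilyl)oxy]methyl}dihydrofuran-2(3H)-one
Conditions: t-BuPh2SiCl, imidazole, DMF, rt
Reagents that add atoms: tert-butyl(chloro)diphenylsilane, CC(C)(C)[Si](Cl)(c1ccccc1)c1ccccc1
Why: Silylation of the only hydroxyl gives a non-participating ether that should survive the enolate, organolithium and Lewis acid steps (standard silyl protection).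

**Step 2**
Reactants: 2 (R)-5-{[(tert-butyldiphenylsilyl)oxy]methyl}dihydrofuran-2(3H)-one
Product: 4 (3S,5R)-5-{[(tert-butyldiphenylsilyl)oxy]methyl}-3-hydroxydihydrofuran-2(3H)-one, via potassium enolate 3 (not isolated)
Conditions: KN(SiMe3)2, THF, −78 °C; then 3-phenyl-2-(phenylsulfonyl)oxaziridine, −78 °C; aq NH4Cl
Reagents that add atoms: 3-phenyl-2-(phenylsulfonyl)oxaziridine, O=S(=O)(N1OC1c1ccccc1)c1ccccc1
Why: Davis enolate oxidation; the oxaziridine should approach enolate 3 anti to the C5 silyloxymethyl group, so the new carbinol centre is set trans (3S).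

**Step 3**
Reactants: 4 (3S,5R)-5-{[(tert-butyldiphenylsilyl)oxy]methyl}-3-hydroxydihydrofuran-2(3H)-one
Product: 5 (3R,5R)-5-{[(tert-butyldiphenylsilyl)oxy]methyl}-3-(4-methoxyphenoxy)dihydrofuran-2(3H)-one
Conditions: 4-methoxyphenol, PPh3, DIAD, toluene, 0 °C to rt
Reagents that add atoms: 4-methoxyphenol, COc1ccc(O)cc1
Why: Mitsunobu etherification of the α-hydroxy lactone proceeds by SN2 with inversion, so the trans alcohol should give the required cis (3R) aryl ether and cap this oxygen in the same operation.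

**Step 4**
Reactants: 5 (3R,5R)-5-{[(tert-butyldiphenylsilyl)oxy]methyl}-3-(4-methoxyphenoxy)dihydrofuran-2(3H)-one; 6 ethynyltrimethylsilane
Product: 8 (4R,6R)-7-[(tert-butyldiphenylsilyl)oxy]-6-hydroxy-4-(4-methoxyphenoxy)-1-(trimethylsilyl)hept-1-yn-3-one, via lithium hemiketal alkoxide 7 (not isolated)
Conditions: 6, n-BuLi, THF, −78 °C; then 5, −78 °C; aq NH4Cl
Reagents that add atoms: none
Why: Lithium acetylides add once to γ-lactones at low temperature because the tetrahedral adduct 7 persists until work-up, which frees the hydroxy ynone (acylation of an acetylide by a lactone).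

**Step 5**
Reactants: 8 (4R,6R)-7-[(tert-butyldiphenylsilyl)oxy]-6-hydroxy-4-(4-methoxyphenoxy)-1-(trimethylsilyl)hept-1-yn-3-one
Product: 9 (3R,4R,6R)-7-[(tert-butyldiphenylsilyl)oxy]-4-(4-methoxyphenoxy)-1-(trimethylsilyl)hept-1-yne-3,6-diol
Conditions: Ru[(S,S)-TsDPEN](p-cymene) (preformed amido complex, 3 mol %), i-PrOH, rt
Reagents that add atoms: none
Why: Noyori asymmetric transfer hydrogenation of alkynyl ketones is catalyst-controlled; with the (S,S) ligand the alkynyl group should take the place of the aryl group of acetophenone, which corresponds to the 3R carbinol here.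

**Step 6**
Reactants: 9 (3R,4R,6R)-7-[(tert-butyldiphenylsilyl)oxy]-4-(4-methoxyphenoxy)-1-(trimethylsilyl)hept-1-yne-3,6-diol; 10 1,1-dimethoxypropane
Product: 11 (4R,5R,7R)-7-{[(tert-butyldiphenylsilyl)oxy]methyl}-2-ethyl-5-(4-methoxyphenoxy)-4-[(trimethylsilyl)ethynyl]-1,3-dioxepane (C2 epimers)
Conditions: 10, PPTS (cat.), benzene, 5 Å MS, 50 °C
Reagents that add atoms: none
Why: Acid-catalysed transacetalisation of the 1,4-diol with removal of methanol should close the seven-membered acetal; only these two hydroxyls are free, so no smaller acetal can form.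

**Step 7**
Reactants: 11 (4R,5R,7R)-7-{[(tert-butyldiphenylsilyl)oxy]methyl}-2-ethyl-5-(4-methoxyphenoxy)-4-[(trimethylsilyl)ethynyl]-1,3-dioxepane
Product: 12 (4R,5R,7R)-7-{[(tert-butyldiphenylsilyl)oxy]methyl}-2-ethyl-5-(4-methoxyphenoxy)-4-[(Z)-2-(trimethylsilyl)ethenyl]-1,3-dioxepane (C2 epimers)
Conditions: H2 (1 atm), Lindlar catalyst (Pd/CaCO3 poisoned with Pb(OAc)2), quinoline, hexane–EtOAc, rt
Reagents that add atoms: none
Why: Lindlar semihydrogenation adds hydrogen syn to the silylalkyne and should stop at the (Z)-vinylsilane, the geometry needed for endocyclic capture.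

**Step 8**
Reactants: 12 (4R,5R,7R)-7-{[(tert-butyldiphenylsilyl)oxy]methyl}-2-ethyl-5-(4-methoxyphenoxy)-4-[(Z)-2-(trimethylsilyl)ethenyl]-1,3-dioxepane
Product: 14 (2R,5R,6R,8R,Z)-8-{[(tert-butyldiphenylsilyl)oxy]methyl}-2-ethyl-6-(4-methoxyphenoxy)-5,6,7,8-tetrahydro-2H-oxocin-5-ol, via oxocarbenium ion 13 (not isolated)
Conditions: SnCl4 (2 equiv), CH2Cl2, −78 to −20 °C; then aq NaHCO3
Reagents that add atoms: none
Why: SnCl4 ionises the acetal at the bond between the acetal carbon and the allylic oxygen, giving oxocarbenium ion 13 on the oxygen of the future C8; its carbon is attacked by the silicon-bearing carbon of the (Z)-vinylsilane in an 8-endo closure, and loss of the silyl group from the β-silyl cation gives C3=C4 with retention, so the ring Z geometry follows from the Z vinylsilane. The net change is a one-atom ring enlargement: six atoms of the dioxepane are kept, its second oxygen is pushed out of the ring as the C5 hydroxyl, and C3=C4 is spliced in between C2 and C5. The closest known reaction type is the Lewis acid-promoted acetal–vinylsilane cyclisation that gives 2-substituted allylically unsaturated oxacycles up to oxocenes, combined with the regioselective opening of cyclic acetals of allylic diols known from Prins–pinacol chemistry. The new stereocentre C2 should be set cis to C8, because the (E)-oxocarbenium ion should close through a transition state with the ethyl group and the C8 substituent both pseudo-equatorial. The step needs the acetal to open towards the allylic alkoxide and not towards the C8 oxygen: the isomeric ion could close only in a strained 5-endo mode, and since both ions interconvert through the acetal the productive one should be drained.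

**Step 9**
Reactants: 14 (2R,5R,6R,8R,Z)-8-{[(tert-butyldiphenylsilyl)oxy]methyl}-2-ethyl-6-(4-methoxyphenoxy)-5,6,7,8-tetrahydro-2H-oxocin-5-ol
Product: 15 (2R,5R,6R,8R,Z)-8-{[(tert-butyldiphenylsilyl)oxy]methyl}-2-ethyl-5,6,7,8-tetrahydro-2H-oxocine-5,6-diol
Conditions: (NH4)2Ce(NO3)6, MeCN–H2O (4:1), 0 °C
Reagents that add atoms: none
Why: Oxidative dearylation: the electron-rich 4-methoxyphenyl ether is oxidised to benzoquinone and releases the C6 hydroxyl, while the silyl ether and the olefin should be untouched.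

**Step 10**
Reactants: 15 (2R,5R,6R,8R,Z)-8-{[(tert-butyldiphenylsilyl)oxy]methyl}-2-ethyl-5,6,7,8-tetrahydro-2H-oxocine-5,6-diol
Product: 16 (2R,5R,6R,8R,Z)-8-{[(tert-butyldiphenylsilyl)oxy]methyl}-2-ethyl-5,6,7,8-tetrahydro-2H-oxocine-5,6-diyl diacetate
Conditions: Ac2O, pyridine, DMAP (cat.), CH2Cl2, rt
Reagents that add atoms: acetic anhydride, CC(=O)OC(C)=O
Why: DMAP-catalysed acylation of both secondary hydroxyls installs the two acetates of the target.

**Step 11**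
Reactants: 16 (2R,5R,6R,8R,Z)-8-{[(tert-butyldiphenylsilyl)oxy]methyl}-2-ethyl-5,6,7,8-tetrahydro-2H-oxocine-5,6-diyl diacetate
Product: 17 (2R,5R,6R,8R,Z)-2-ethyl-8-(hydroxymethyl)-5,6,7,8-tetrahydro-2H-oxocine-5,6-diyl diacetate
Conditions: HF·pyridine, pyridine, THF, 0 °C to rt
Reagents that add atoms: none
Why: Buffered fluoride cleaves the primary silyl ether while the acetates should survive (desilylation).

**Step 12**
Reactants: 17 (2R,5R,6R,8R,Z)-2-ethyl-8-(hydroxymethyl)-5,6,7,8-tetrahydro-2H-oxocine-5,6-diyl diacetate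
Product: 18 (2R,5R,6R,8R,Z)-2-ethyl-8-formyl-5,6,7,8-tetrahydro-2H-oxocine-5,6-diyl diacetate
Conditions: Dess–Martin periodinane, NaHCO3, CH2Cl2, 0 °C to rt
Reagents that add atoms: none
Why: Dess–Martin oxidation under buffered conditions should give the α-alkoxy aldehyde without epimerisation at C8; it is used at once.

**Step 13**
Reactants: 18 (2R,5R,6R,8R,Z)-2-ethyl-8-formyl-5,6,7,8-tetrahydro-2H-oxocine-5,6-diyl diacetate
Product: 19 (2R,5R,6R,8R,Z)-2-ethyl-8-[(1S)-1-hydroxybut-3-en-1-yl]-5,6,7,8-tetrahydro-2H-oxocine-5,6-diyl diacetate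
Conditions: diisopropyl (R,R)-tartrate allylboronate, 4 Å MS, toluene, −78 °C; then aq NaHCO3
Reagents that add atoms: diisopropyl (4R,5R)-2-(prop-2-en-1-yl)-1,3,2-dioxaborolane-4,5-dicarboxylate, C=CCB1O[C@@H](C(=O)OC(C)C)[C@@H](O1)C(=O)OC(C)C
Why: Roush asymmetric allylboration through a closed chair transition state; the (R,R)-tartrate reagent should give the 1S carbinol, which is also the anti (Felkin) product of this α-alkoxy aldehyde, so reagent and substrate control are matched.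

**Step 14**
Reactants: 19 (2R,5R,6R,8R,Z)-2-ethyl-8-[(1S)-1-hydroxybut-3-en-1-yl]-5,6,7,8-tetrahydro-2H-oxocine-5,6-diyl diacetate
Product: 20 (2R,5R,6R,8R,Z)-8-[(1R)-1-chlorobut-3-en-1-yl]-2-ethyl-5,6,7,8-tetrahydro-2H-oxocine-5,6-diyl diacetate
Conditions: CCl4, P(n-C8H17)3, toluene, 60 °C
Reagents that add atoms: tetrachloromethane, ClC(Cl)(Cl)Cl
Why: Appel-type chlorination: the phosphorus-activated hydroxyl is displaced by chloride in an SN2 step, so the 1S alcohol should give the 1R chloride with inversion.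

**Step 15**
Reactants: 20 (2R,5R,6R,8R,Z)-8-[(1R)-1-chlorobut-3-en-1-yl]-2-ethyl-5,6,7,8-tetrahydro-2H-oxocine-5,6-diyl diacetate; 21 (but-3-en-1-yn-1-yl)trimethylsilane
Product: 22 (2R,5R,6R,8R,Z)-8-[(1R,3Z)-1-chloro-6-(trimethylsilyl)hex-3-en-5-yn-1-yl]-2-ethyl-5,6,7,8-tetrahydro-2H-oxocine-5,6-diyl diacetate
Conditions: 21 (4 equiv), second-generation Grubbs catalyst RuCl2(=CHPh)(H2IMes)(PCy3) (10 mol %), CH2Cl2, 40 °C
Reagents that add atoms: none
Why: Cross-metathesis of a terminal olefin with a conjugated enyne is known to favour the Z-enyne; the ring olefin is cis-disubstituted and flanked by two oxygenated carbons and should not compete.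

**Step 16**
Reactants: 22 (2R,5R,6R,8R,Z)-8-[(1R,3Z)-1-chloro-6-(trimethylsilyl)hex-3-en-5-yn-1-yl]-2-ethyl-5,6,7,8-tetrahydro-2H-oxocine-5,6-diyl diacetate
Product: 23 (2R,5R,6R,8R,Z)-8-[(1R,3Z)-1-chlorohex-3-en-5-yn-1-yl]-2-ethyl-5,6,7,8-tetrahydro-2H-oxocine-5,6-diyl diacetate
Conditions: Bu4NF, AcOH, THF, 0 °C
Reagents that add atoms: none
Why: Fluoride cleaves the alkynyl C–Si bond selectively, and the acetic acid buffer should preserve the acetates and the alkyl chloride (protodesilylation).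

**Compound list**

1 | (R)-5-(hydroxymethyl)dihydrofuran-2(3H)-one | OC[C@H]1CCC(=O)O1 | starting material
2 | (R)-5-{[(tert-butyldiphenylsilyl)oxy]methyl}dihydrofuran-2(3H)-one | CC(C)(C)[Si](c1ccccc1)(c1ccccc1)OC[C@H]1CCC(=O)O1 | intermediate
3 | potassium enolate of 2 | CC(C)(C)[Si](c1ccccc1)(c1ccccc1)OC[C@H]1CC=C([O-])O1.[K+] | intermediate
4 | (3S,5R)-5-{[(tert-butyldiphenylsilyl)oxy]methyl}-3-hydroxydihydrofuran-2(3H)-one | CC(C)(C)[Si](c1ccccc1)(c1ccccc1)OC[C@H]1C[C@H](O)C(=O)O1 | intermediate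
5 | (3R,5R)-5-{[(tert-butyldiphenylsilyl)oxy]methyl}-3-(4-methoxyphenoxy)dihydrofuran-2(3H)-one | CC(C)(C)[Si](c1ccccc1)(c1ccccc1)OC[C@H]1C[C@@H](Oc2ccc(OC)cc2)C(=O)O1 | intermediate
6 | ethynyltrimethylsilane | C#C[Si](C)(C)C | starting material
7 | lithium hemiketal alkoxide (adduct of lithium (trimethylsilyl)acetylide and 5) | CC(C)(C)[Si](c1ccccc1)(c1ccccc1)OC[C@H]1C[C@@H](Oc2ccc(OC)cc2)C([O-])(C#C[Si](C)(C)C)O1.[Li+] | intermediate
8 | (4R,6R)-7-[(tert-butyldiphenylsilyl)oxy]-6-hydroxy-4-(4-methoxyphenoxy)-1-(trimethylsilyl)hept-1-yn-3-one | CC(C)(C)[Si](c1ccccc1)(c1ccccc1)OC[C@H](O)C[C@@H](Oc1ccc(OC)cc1)C(=O)C#C[Si](C)(C)C | intermediate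
9 | (3R,4R,6R)-7-[(tert-butyldiphenylsilyl)oxy]-4-(4-methoxyphenoxy)-1-(trimethylsilyl)hept-1-yne-3,6-diol | CC(C)(C)[Si](c1ccccc1)(c1ccccc1)OC[C@H](O)C[C@@H](Oc1ccc(OC)cc1)[C@H](O)C#C[Si](C)(C)C | intermediate
10 | 1,1-dimethoxypropane | CCC(OC)OC | starting material
11 | (4R,5R,7R)-7-{[(tert-butyldiphenylsilyl)oxy]methyl}-2-ethyl-5-(4-methoxyphenoxy)-4-[(trimethylsilyl)ethynyl]-1,3-dioxepane (C2 epimers) | CC(C)(C)[Si](c1ccccc1)(c1ccccc1)OC[C@H]1C[C@@H](Oc2ccc(OC)cc2)[C@@H](C#C[Si](C)(C)C)OC(CC)O1 | intermediate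
12 | (4R,5R,7R)-7-{[(tert-butyldiphenylsilyl)oxy]methyl}-2-ethyl-5-(4-methoxyphenoxy)-4-[(Z)-2-(trimethylsilyl)ethenyl]-1,3-dioxepane (C2 epimers) | CC(C)(C)[Si](c1ccccc1)(c1ccccc1)OC[C@H]1C[C@@H](Oc2ccc(OC)cc2)[C@@H](/C=C\[Si](C)(C)C)OC(CC)O1 | intermediate
13 | oxocarbenium ion from acetal opening of 12 (tin alkoxide zwitterion) | CC(C)(C)[Si](c1ccccc1)(c1ccccc1)OC[C@@H](C[C@@H](Oc1ccc(OC)cc1)[C@@H](/C=C\[Si](C)(C)C)O[Sn-](Cl)(Cl)(Cl)Cl)[O+]=CCC | intermediate
14 | (2R,5R,6R,8R,Z)-8-{[(tert-butyldiphenylsilyl)oxy]methyl}-2-ethyl-6-(4-methoxyphenoxy)-5,6,7,8-tetrahydro-2H-oxocin-5-ol | CC(C)(C)[Si](c1ccccc1)(c1ccccc1)OC[C@H]1C[C@@H](Oc2ccc(OC)cc2)[C@H](O)/C=C\[C@@H](CC)O1 | intermediate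
15 | (2R,5R,6R,8R,Z)-8-{[(tert-butyldiphenylsilyl)oxy]methyl}-2-ethyl-5,6,7,8-tetrahydro-2H-oxocine-5,6-diol | CC(C)(C)[Si](c1ccccc1)(c1ccccc1)OC[C@H]1C[C@@H](O)[C@H](O)/C=C\[C@@H](CC)O1 | intermediate
16 | (2R,5R,6R,8R,Z)-8-{[(tert-butyldiphenylsilyl)oxy]methyl}-2-ethyl-5,6,7,8-tetrahydro-2H-oxocine-5,6-diyl diacetate | CC(C)(C)[Si](c1ccccc1)(c1ccccc1)OC[C@H]1C[C@@H](OC(C)=O)[C@H](OC(C)=O)/C=C\[C@@H](CC)O1 | intermediate
17 | (2R,5R,6R,8R,Z)-2-ethyl-8-(hydroxymethyl)-5,6,7,8-tetrahydro-2H-oxocine-5,6-diyl diacetate | OC[C@H]1C[C@@H](OC(C)=O)[C@H](OC(C)=O)/C=C\[C@@H](CC)O1 | intermediate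
18 | (2R,5R,6R,8R,Z)-2-ethyl-8-formyl-5,6,7,8-tetrahydro-2H-oxocine-5,6-diyl diacetate | O=C[C@H]1C[C@@H](OC(C)=O)[C@H](OC(C)=O)/C=C\[C@@H](CC)O1 | intermediate
19 | (2R,5R,6R,8R,Z)-2-ethyl-8-[(1S)-1-hydroxybut-3-en-1-yl]-5,6,7,8-tetrahydro-2H-oxocine-5,6-diyl diacetate | C=CC[C@H](O)[C@H]1C[C@@H](OC(C)=O)[C@H](OC(C)=O)/C=C\[C@@H](CC)O1 | intermediate
20 | (2R,5R,6R,8R,Z)-8-[(1R)-1-chlorobut-3-en-1-yl]-2-ethyl-5,6,7,8-tetrahydro-2H-oxocine-5,6-diyl diacetate | C=CC[C@@H](Cl)[C@H]1C[C@@H](OC(C)=O)[C@H](OC(C)=O)/C=C\[C@@H](CC)O1 | intermediate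
21 | (but-3-en-1-yn-1-yl)trimethylsilane | C=CC#C[Si](C)(C)C | starting material
22 | (2R,5R,6R,8R,Z)-8-[(1R,3Z)-1-chloro-6-(trimethylsilyl)hex-3-en-5-yn-1-yl]-2-ethyl-5,6,7,8-tetrahydro-2H-oxocine-5,6-diyl diacetate | C[Si](C)(C)C#C/C=C\C[C@@H](Cl)[C@H]1C[C@@H](OC(C)=O)[C@H](OC(C)=O)/C=C\[C@@H](CC)O1 | intermediate
23 | (2R,5R,6R,8R,Z)-8-[(1R,3Z)-1-chlorohex-3-en-5-yn-1-yl]-2-ethyl-5,6,7,8-tetrahydro-2H-oxocine-5,6-diyl diacetate | C#C/C=C\C[C@@H](Cl)[C@H]1C[C@@H](OC(C)=O)[C@H](OC(C)=O)/C=C\[C@@H](CC)O1 | target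

**Total steps:** 16. **Longest linear sequence:** 16 (from 1).

**Steps most likely to fail**

Step 8. The acetal may open mainly on the wrong side, or the vinylsilane, made less nucleophilic by the neighbouring tin alkoxide, may capture the oxocarbenium ion too slowly, so that the ion is lost by hydrolysis or proton loss. The fallback sets out from 8 and closes the ring from an open-chain mixed acetal, which can ionise productively only on the C8 oxygen. Ethyl prop-1-enyl ether with PPTS should convert 8 into the 1-ethoxypropyl ether, (4R,6R)-7-[(tert-butyldiphenylsilyl)oxy]-6-(1-ethoxypropoxy)-4-(4-methoxyphenoxy)-1-(trimethylsilyl)hept-1-yn-3-one F1. Transfer hydrogenation as in step 5 should give the propargylic alcohol F2. Acetylation (Ac2O, pyridine, DMAP) should give the acetate F3, and Lindlar semihydrogenation the (Z)-vinylsilane F4. SnCl4 in CH2Cl2 at −78 to −20 °C should then give the 5-acetoxy oxocene F5 by the acetal–vinylsilane cyclisation of acyclic mixed acetals. K2CO3 in MeOH removes the acetate, and the route is rejoined at 14.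

Step 15. The cross-metathesis may give poor Z/E control, or the catalyst may engage the ring olefin and open the oxocene. The fallback sets out from 20. OsO4 (cat.), NaIO4 and 2,6-lutidine in dioxane–water should cleave the more accessible terminal olefin to the aldehyde, (2R,5R,6R,8R,Z)-8-[(1R)-1-chloro-3-oxopropyl]-2-ethyl-5,6,7,8-tetrahydro-2H-oxocine-5,6-diyl diacetate F6. Stork–Zhao olefination ((iodomethyl)triphenylphosphonium iodide, NaN(SiMe3)2, THF–DMPU, −78 °C) should give the (Z)-vinyl iodide F7. Sonogashira coupling with 6 (Pd(PPh3)4, CuI, i-Pr2NH) returns to the route at 22.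

Step 6. The 1,4-diol may give open-chain or oligomeric mixed acetals under equilibrium conditions, because closure of a seven-membered acetal is entropically poor. The fallback sets out from 9 and replaces the reversible exchange by a kinetically controlled condensation. Me3SiCl and imidazole should give the bis(trimethylsilyl) ether, (3R,4R,6R)-7-[(tert-butyldiphenylsilyl)oxy]-4-(4-methoxyphenoxy)-1-(trimethylsilyl)-3,6-bis[(trimethylsilyl)oxy]hept-1-yne F8. Propanal with Me3SiOTf (cat.) in CH2Cl2 at −78 °C (Noyori acetalisation, driven by siloxane formation) should then give 11.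

**Further compounds**

F1 | step 8 | (4R,6R)-7-[(tert-butyldiphenylsilyl)oxy]-6-(1-ethoxypropoxy)-4-(4-methoxyphenoxy)-1-(trimethylsilyl)hept-1-yn-3-one | CC(C)(C)[Si](c1ccccc1)(c1ccccc1)OC[C@H](OC(CC)OCC)C[C@@H](Oc1ccc(OC)cc1)C(=O)C#C[Si](C)(C)C
F2 | step 8 | (3R,4R,6R)-7-[(tert-butyldiphenylsilyl)oxy]-6-(1-ethoxypropoxy)-4-(4-methoxyphenoxy)-1-(trimethylsilyl)hept-1-yn-3-ol | CC(C)(C)[Si](c1ccccc1)(c1ccccc1)OC[C@H](OC(CC)OCC)C[C@@H](Oc1ccc(OC)cc1)[C@H](O)C#C[Si](C)(C)C
F3 | step 8 | (3R,4R,6R)-7-[(tert-butyldiphenylsilyl)oxy]-6-(1-ethoxypropoxy)-4-(4-methoxyphenoxy)-1-(trimethylsilyl)hept-1-yn-3-yl acetate | CC(C)(C)[Si](c1ccccc1)(c1ccccc1)OC[C@H](OC(CC)OCC)C[C@@H](Oc1ccc(OC)cc1)[C@H](OC(C)=O)C#C[Si](C)(C)C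
F4 | step 8 | (1Z,3R,4R,6R)-7-[(tert-butyldiphenylsilyl)oxy]-6-(1-ethoxypropoxy)-4-(4-methoxyphenoxy)-1-(trimethylsilyl)hept-1-en-3-yl acetate | CC(C)(C)[Si](c1ccccc1)(c1ccccc1)OC[C@H](OC(CC)OCC)C[C@@H](Oc1ccc(OC)cc1)[C@H](OC(C)=O)/C=C\[Si](C)(C)C
F5 | step 8 | (2R,5R,6R,8R,Z)-8-{[(tert-butyldiphenylsilyl)oxy]methyl}-2-ethyl-6-(4-methoxyphenoxy)-5,6,7,8-tetrahydro-2H-oxocin-5-yl acetate | CC(C)(C)[Si](c1ccccc1)(c1ccccc1)OC[C@H]1C[C@@H](Oc2ccc(OC)cc2)[C@H](OC(C)=O)/C=C\[C@@H](CC)O1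
F6 | step 15 | (2R,5R,6R,8R,Z)-8-[(1R)-1-chloro-3-oxopropyl]-2-ethyl-5,6,7,8-tetrahydro-2H-oxocine-5,6-diyl diacetate | O=CC[C@@H](Cl)[C@H]1C[C@@H](OC(C)=O)[C@H](OC(C)=O)/C=C\[C@@H](CC)O1
F7 | step 15 | (2R,5R,6R,8R,Z)-8-[(1R,3Z)-1-chloro-4-iodobut-3-en-1-yl]-2-ethyl-5,6,7,8-tetrahydro-2H-oxocine-5,6-diyl diacetate | I/C=C\C[C@@H](Cl)[C@H]1C[C@@H](OC(C)=O)[C@H](OC(C)=O)/C=C\[C@@H](CC)O1
F8 | step 6 | (3R,4R,6R)-7-[(tert-butyldiphenylsilyl)oxy]-4-(4-methoxyphenoxy)-1-(trimethylsilyl)-3,6-bis[(trimethylsilyl)oxy]hept-1-yne | CC(C)(C)[Si](c1ccccc1)(c1ccccc1)OC[C@H](O[Si](C)(C)C)C[C@@H](Oc1ccc(OC)cc1)[C@H](O[Si](C)(C)C)C#C[Si](C)(C)C
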